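**Retrosynthetic overview**
- The last two operations only unmask the two aldehydes: the side-chain CHO from an N-acyloxazolidinone (hydrozirconation) and the ring CHO from a dioxolane.
- Key disconnection: the CH2–CH= bond between the CH2CH2 spacer and the (E)-trisubstituted alkene, made by nickel-electrocatalytic decarboxylative alkenylation of a redox-active ester with an (E)-alkenyl iodide (from Negishi carboalumination).
- Enabling feature: the side chain has an unbranched CH2–CH2 link between the formyl-bearing stereocentre and the (E)-C=C, so the CH2 next to the alkene CH is a primary, non-stereogenic carbon that can be generated as a carboxyl-derived radical; the only ring, the cyclopentene, has a fully substituted C=C that should not trap it.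
- The cyclopentene is formed last of the rings, by contraction of a six-membered ring: bought cyclohexanone, then cyclohexenylmethyl acetate, then ozonolysis and intramolecular aldol condensation, which delivers CH2OAc and CHO on the tetrasubstituted C=C already differentiated.
- Stereocentres: the side-chain centre by auxiliary-controlled titanium-enolate Michael addition to tert-butyl acrylate (which also brings the carboxyl carbon later extruded as CO2); the ring centre by diastereotopic-group-selective deprotonation of the 4-substituted cyclohexanone.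

Key step: step 13

Assumption: the sense of the asymmetric deprotonation in step 5 is taken from 4-alkylcyclohexanones, where the (S,S)-configured lithium bis(1-phenylethyl)amide leads to the (R)-enol derivative; if the opposite sense is found, the (R,R)-amide is used with no other change.

**Route**

Step 1
Reactants: 1 5-bromo-2-methylpent-2-ene
Product: 2 6-methylhept-5-en-1-yne
Conditions: HC≡CLi·H2N(CH2)2NH2, DMSO, 10 °C → rt
Reagents that add atoms: lithium acetylide–ethylenediamine complex, [Li+].[C-]#C.NCCN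
Why: SN2 alkylation of lithium acetylide by a primary homoallylic bromide in DMSO, with no stereocentre involved.

Step 2
Reactants: 2 6-methylhept-5-en-1-yne
Product: 4 (E)-1-iodo-2,6-dimethylhepta-1,5-diene, via alkenylalane 3 (not isolated)
Conditions: Me3Al, Cp2ZrCl2 (cat.), CH2Cl2, rt; then I2, THF, −30 → 0 °C
Reagents that add atoms: trimethylaluminium, C[Al](C)C; iodine, II
Why: Negishi carboalumination adds methyl and aluminium syn across the terminal alkyne with methyl on the internal carbon, and iodinolysis of the C–Al bond goes with retention, so the E alkene should result.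

Step 3
Reactants: 5 2-(4-oxocyclohexyl)acetic acid; 6 (R)-4-benzyloxazolidin-2-one
Product: 8 (R)-4-benzyl-3-[2-(4-oxocyclohexyl)acetyl]oxazolidin-2-one, via mixed anhydride 7 (not isolated)
Conditions: t-BuCOCl, Et3N, THF, −20 °C; then 6, LiCl, −20 °C → rt
Reagents that add atoms: none
Why: N-acylation of the oxazolidinone through the mixed pivalic anhydride, in which the unhindered acyl group is transferred and the ketone is untouched; no stereocentre is formed.

Step 4
Reactants: 8 (R)-4-benzyl-3-[2-(4-oxocyclohexyl)acetyl]oxazolidin-2-one; 9 tert-butyl acrylate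
Product: 11 tert-butyl (4R)-5-[(4R)-4-benzyl-2-oxooxazolidin-3-yl]-5-oxo-4-(4-oxocyclohexyl)pentanoate, via titanium enolate 10 (not isolated)
Conditions: TiCl3(OiPr) [TiCl4 + Ti(OiPr)4, 3:1], iPr2NEt, CH2Cl2, 0 °C; then 9, 0 °C; aq. NH4Cl
Reagents that add atoms: none
Why: Michael addition of the chelated (Z)-titanium enolate of an N-acyloxazolidinone to an acrylate, in which the acrylate approaches the enolate face opposite the benzyl group and should set the (R) side-chain stereocentre, while the ketone is spared because only the chelating imide is enolised.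

Step 5
Reactants: 11 tert-butyl (4R)-5-[(4R)-4-benzyl-2-oxooxazolidin-3-yl]-5-oxo-4-(4-oxocyclohexyl)pentanoate
Product: 13 tert-butyl (4R)-5-[(4R)-4-benzyl-2-oxooxazolidin-3-yl]-5-oxo-4-[(1R)-4-(trifluoromethanesulfonyloxy)cyclohex-3-en-1-yl]pentanoate, via lithium enolate 12 (not isolated)
Conditions: lithium (S,S)-bis(1-phenylethyl)amide [(S,S)-bis(1-phenylethyl)amine + n-BuLi], LiCl, THF, −78 °C; then N-(5-chloropyridin-2-yl)bis(trifluoromethanesulfonyl)imide, −78 → 0 °C
Reagents that add atoms: N-(5-chloropyridin-2-yl)bis(trifluoromethanesulfonyl)imide, O=S(=O)(N(c1ccc(Cl)cn1)S(=O)(=O)C(F)(F)F)C(F)(F)F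
Why: Asymmetric deprotonation of a 4-substituted cyclohexanone by a chiral lithium amide followed by O-sulfonylation of the enolate: the base selects one of the two diastereotopic α-methylene groups, so the position of the new C=C makes the ring carbon (R) under reagent control (any minor ring epimer is a diastereomer and is removed by chromatography), and the α-branched imide C–H is not removed because its enolate would suffer allylic strain.

Step 6
Reactants: 13 tert-butyl (4R)-5-[(4R)-4-benzyl-2-oxooxazolidin-3-yl]-5-oxo-4-[(1R)-4-(trifluoromethanesulfonyloxy)cyclohex-3-en-1-yl]pentanoate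
Product: 14 tert-butyl (4R)-5-[(4R)-4-benzyl-2-oxooxazolidin-3-yl]-4-[(1R)-4-(hydroxymethyl)cyclohex-3-en-1-yl]-5-oxopentanoate
Conditions: Bu3SnCH2OH, Pd(PPh3)4 (cat.), LiCl, 1,4-dioxane, 95 °C
Reagents that add atoms: (tributylstannyl)methanol, CCCC[Sn](CCCC)(CCCC)CO
Why: Migita–Kosugi–Stille coupling of an enol triflate with a hydroxymethylstannane, in which zerovalent palladium inserts into the C–O bond of the triflate and CH2OH is transferred from tin without change at either stereocentre.

Step 7
Reactants: 14 tert-butyl (4R)-5-[(4R)-4-benzyl-2-oxooxazolidin-3-yl]-4-[(1R)-4-(hydroxymethyl)cyclohex-3-en-1-yl]-5-oxopentanoate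
Product: 15 tert-butyl (4R)-4-[(1R)-4-(acetoxymethyl)cyclohex-3-en-1-yl]-5-[(4R)-4-benzyl-2-oxooxazolidin-3-yl]-5-oxopentanoate
Conditions: Ac2O, pyridine, DMAP (cat.), CH2Cl2, 0 °C → rt
Reagents that add atoms: acetic anhydride, CC(=O)OC(C)=O
Why: Acylation of the primary allylic alcohol, placing the acetate of the target before the ring is cut.

Step 8
Reactants: 15 tert-butyl (4R)-4-[(1R)-4-(acetoxymethyl)cyclohex-3-en-1-yl]-5-[(4R)-4-benzyl-2-oxooxazolidin-3-yl]-5-oxopentanoate
Product: 17 tert-butyl (4R)-4-[(3R)-7-acetoxy-1,6-dioxoheptan-3-yl]-5-[(4R)-4-benzyl-2-oxooxazolidin-3-yl]-5-oxopentanoate, via ozonide 16 (not isolated)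
Conditions: O3, CH2Cl2, −78 °C (to the end point of a dye indicator); then Me2S, −78 °C → rt
Reagents that add atoms: ozone, [O-][O+]=O
Why: Ozonolysis of the only C=C bond with reductive work-up gives the keto aldehyde; the former ring stereocentre is not α to either new carbonyl and should be retained.

Step 9
Reactants: 17 tert-butyl (4R)-4-[(3R)-7-acetoxy-1,6-dioxoheptan-3-yl]-5-[(4R)-4-benzyl-2-oxooxazolidin-3-yl]-5-oxopentanoate
Product: 19 tert-butyl (4R)-4-[(1S)-3-(acetoxymethyl)-2-formylcyclopent-2-en-1-yl]-5-[(4R)-4-benzyl-2-oxooxazolidin-3-yl]-5-oxopentanoate, via aldol 18 (not isolated)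
Conditions: dibenzylammonium trifluoroacetate (cat.), toluene, 50 °C
Reagents that add atoms: none
Why: Amine-catalysed intramolecular aldol condensation, in which the enamine of the aldehyde attacks the more electrophilic acetoxymethyl ketone to close the five-membered ring and dehydration gives the conjugated tetrasubstituted enal, so the six-membered ring is contracted to the cyclopentene with CH2OAc and CHO in place and no stereocentre is touched.

Step 10
Reactants: 19 tert-butyl (4R)-4-[(1S)-3-(acetoxymethyl)-2-formylcyclopent-2-en-1-yl]-5-[(4R)-4-benzyl-2-oxooxazolidin-3-yl]-5-oxopentanoate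
Product: 20 (4R)-4-[(1S)-3-(acetoxymethyl)-2-formylcyclopent-2-en-1-yl]-5-[(4R)-4-benzyl-2-oxooxazolidin-3-yl]-5-oxopentanoic acid
Conditions: CF3CO2H, CH2Cl2, 0 °C → rt
Reagents that add atoms: none
Why: Acidolysis of the tert-butyl ester, which the enal, the imide and the acetate (on an electron-poor alkene, so not prone to ionise) should survive.

Step 11
Reactants: 20 (4R)-4-[(1S)-3-(acetoxymethyl)-2-formylcyclopent-2-en-1-yl]-5-[(4R)-4-benzyl-2-oxooxazolidin-3-yl]-5-oxopentanoic acid
Product: 21 1,3-dioxoisoindolin-2-yl (4R)-4-[(1S)-3-(acetoxymethyl)-2-formylcyclopent-2-en-1-yl]-5-[(4R)-4-benzyl-2-oxooxazolidin-3-yl]-5-oxopentanoate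
Conditions: N-hydroxyphthalimide, DIC, DMAP (cat.), CH2Cl2, rt
Reagents that add atoms: N-hydroxyphthalimide, O=C1c2ccccc2C(=O)N1O
Why: Carbodiimide esterification of the unhindered primary acid gives the redox-active N-acyloxyphthalimide.

Step 12
Reactants: 21 1,3-dioxoisoindolin-2-yl (4R)-4-[(1S)-3-(acetoxymethyl)-2-formylcyclopent-2-en-1-yl]-5-[(4R)-4-benzyl-2-oxooxazolidin-3-yl]-5-oxopentanoate
Product: 22 1,3-dioxoisoindolin-2-yl (4R)-4-[(1S)-3-(acetoxymethyl)-2-(1,3-dioxolan-2-yl)cyclopent-2-en-1-yl]-5-[(4R)-4-benzyl-2-oxooxazolidin-3-yl]-5-oxopentanoate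
Conditions: TMSOCH2CH2OTMS, TMSOTf (cat.), CH2Cl2, −78 → −20 °C; pyridine quench
Reagents that add atoms: 1,2-bis(trimethylsilyloxy)ethane, C[Si](C)(C)OCCO[Si](C)(C)C
Why: Silyl-transfer acetalisation converts the enal to its dioxolane at low temperature without shifting the double bond, which masks the aldehyde for the reductive steps 13 and 14.

Step 13
Reactants: 22 1,3-dioxoisoindolin-2-yl (4R)-4-[(1S)-3-(acetoxymethyl)-2-(1,3-dioxolan-2-yl)cyclopent-2-en-1-yl]-5-[(4R)-4-benzyl-2-oxooxazolidin-3-yl]-5-oxopentanoate; 4 (E)-1-iodo-2,6-dimethylhepta-1,5-diene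
Product: 23 [(3S)-3-[(2R,5E)-1-[(4R)-4-benzyl-2-oxooxazolidin-3-yl]-6,10-dimethyl-1-oxoundeca-5,9-dien-2-yl]-2-(1,3-dioxolan-2-yl)cyclopent-1-en-1-yl]methyl acetate
Conditions: 4 (excess), NiCl2·6H2O (cat.), 2,2′-bipyridine (cat.), AgNO3 (0.3 equiv), DMF, undivided cell, Mg anode, reticulated vitreous carbon cathode, constant current, rt
Reagents that add atoms: none
Why: Cathodic reduction gives low-valent nickel–bipyridine, which adds oxidatively to alkenyl iodide 4; single-electron reduction of the N-acyloxyphthalimide expels phthalimide anion and CO2 and leaves the primary alkyl radical, which is captured by the divalent alkenylnickel species, and reductive elimination from trivalent nickel forms the C(sp3)–C(sp2) bond. The closest known reaction type is the nickel-electrocatalytic decarboxylative alkenylation of primary redox-active esters with alkenyl halides, used to assemble polyene terpenoid chains. No ring is closed and no stereocentre is formed: the E geometry is carried over from 4 because the alkenyl–nickel bond keeps its configuration, and the two existing stereocentres lie two and three bonds from the radical carbon. The selectivity needed is capture of the radical by nickel ahead of 5-exo attack on the ring C=C and ahead of any reaction of nickel with the allylic acetate; the ring carbon that would be attacked is fully substituted and carries the dioxolane, so closure would have to build a quaternary centre, and the tetrasubstituted alkene should bind zerovalent nickel far more slowly than the alkenyl iodide reacts. In one operation the step installs the whole C9 dienyl terminus with its E double bond and removes the carboxyl carbon that served as the handle.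

Step 14
Reactants: 23 [(3S)-3-[(2R,5E)-1-[(4R)-4-benzyl-2-oxooxazolidin-3-yl]-6,10-dimethyl-1-oxoundeca-5,9-dien-2-yl]-2-(1,3-dioxolan-2-yl)cyclopent-1-en-1-yl]methyl acetate
Product: 24 [(3S)-3-[(2R,5E)-6,10-dimethyl-1-oxoundeca-5,9-dien-2-yl]-2-(1,3-dioxolan-2-yl)cyclopent-1-en-1-yl]methyl acetate
Conditions: Cp2Zr(H)Cl, THF, rt; H2O work-up
Reagents that add atoms: none
Why: Hydrozirconation of the exocyclic imide carbonyl (the reduction of tertiary amides and N-acyloxazolidinones to aldehydes by Cp2Zr(H)Cl) gives a zirconium-bound hemiaminal that is not reduced further and releases the aldehyde and the auxiliary on work-up, while the acetate, the acetal and the trisubstituted alkenes react much more slowly and the neutral conditions should leave the α-stereocentre intact.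

Step 15
Reactants: 24 [(3S)-3-[(2R,5E)-6,10-dimethyl-1-oxoundeca-5,9-dien-2-yl]-2-(1,3-dioxolan-2-yl)cyclopent-1-en-1-yl]methyl acetate
Product: 25 [(3S)-2-formyl-3-[(2R,5E)-6,10-dimethyl-1-oxoundeca-5,9-dien-2-yl]cyclopent-1-en-1-yl]methyl acetate
Conditions: p-TsOH·H2O (cat.), THF/H2O, rt
Reagents that add atoms: water, O
Why: Acid-catalysed hydrolysis of the dioxolane of a conjugated aldehyde, which ionises easily to an allylic oxocarbenium ion, so mild acid should suffice and the acetate, the E alkene and the α-stereocentre of the saturated aldehyde should survive.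

**Compound list**
1 | 5-bromo-2-methylpent-2-ene | CC(C)=CCCBr | starting material
2 | 6-methylhept-5-en-1-yne | C#CCCC=C(C)C | intermediate
3 | (E)-(2,6-dimethylhepta-1,5-dien-1-yl)dimethylalane | C[Al](C)/C=C(\C)CCC=C(C)C | intermediate
4 | (E)-1-iodo-2,6-dimethylhepta-1,5-diene | I/C=C(\C)CCC=C(C)C | intermediate
5 | 2-(4-oxocyclohexyl)acetic acid | O=C1CCC(CC(=O)O)CC1 | starting material
6 | (R)-4-benzyloxazolidin-2-one | O=C1N[C@H](Cc2ccccc2)CO1 | starting material
7 | 2-(4-oxocyclohexyl)acetic pivalic anhydride | CC(C)(C)C(=O)OC(=O)CC1CCC(=O)CC1 | intermediate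
8 | (R)-4-benzyl-3-[2-(4-oxocyclohexyl)acetyl]oxazolidin-2-one | O=C1CCC(CC(=O)N2[C@H](Cc3ccccc3)COC2=O)CC1 | intermediate
9 | tert-butyl acrylate | C=CC(=O)OC(C)(C)C | starting material
10 | dichloro(isopropoxy)titanium (Z)-enolate of 8 | O=C1CCC(/C=C(\O[Ti](Cl)(Cl)OC(C)C)N2[C@H](Cc3ccccc3)COC2=O)CC1 | intermediate
11 | tert-butyl (4R)-5-[(4R)-4-benzyl-2-oxooxazolidin-3-yl]-5-oxo-4-(4-oxocyclohexyl)pentanoate | O=C1CCC([C@H](C(=O)N2[C@H](Cc3ccccc3)COC2=O)CCC(=O)OC(C)(C)C)CC1 | intermediate
12 | lithium (4R)-4-[(2R)-1-[(4R)-4-benzyl-2-oxooxazolidin-3-yl]-5-tert-butoxy-1,5-dioxopentan-2-yl]cyclohex-1-en-1-olate | [Li]OC1=CC[C@H]([C@H](C(=O)N2[C@H](Cc3ccccc3)COC2=O)CCC(=O)OC(C)(C)C)CC1 | intermediate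
13 | tert-butyl (4R)-5-[(4R)-4-benzyl-2-oxooxazolidin-3-yl]-5-oxo-4-[(1R)-4-(trifluoromethanesulfonyloxy)cyclohex-3-en-1-yl]pentanoate | O=S(=O)(OC1=CC[C@H]([C@H](C(=O)N2[C@H](Cc3ccccc3)COC2=O)CCC(=O)OC(C)(C)C)CC1)C(F)(F)F | intermediate
14 | tert-butyl (4R)-5-[(4R)-4-benzyl-2-oxooxazolidin-3-yl]-4-[(1R)-4-(hydroxymethyl)cyclohex-3-en-1-yl]-5-oxopentanoate | OCC1=CC[C@H]([C@H](C(=O)N2[C@H](Cc3ccccc3)COC2=O)CCC(=O)OC(C)(C)C)CC1 | intermediate
15 | tert-butyl (4R)-4-[(1R)-4-(acetoxymethyl)cyclohex-3-en-1-yl]-5-[(4R)-4-benzyl-2-oxooxazolidin-3-yl]-5-oxopentanoate | CC(=O)OCC1=CC[C@H]([C@H](C(=O)N2[C@H](Cc3ccccc3)COC2=O)CCC(=O)OC(C)(C)C)CC1 | intermediate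
16 | secondary ozonide (1,2,4-trioxolane across the former alkene carbons) of 15, mixture of isomers at the two acetal carbons | CC(=O)OCC12CC[C@@H]([C@H](C(=O)N3[C@H](Cc4ccccc4)COC3=O)CCC(=O)OC(C)(C)C)CC(OO1)O2 | intermediate
17 | tert-butyl (4R)-4-[(3R)-7-acetoxy-1,6-dioxoheptan-3-yl]-5-[(4R)-4-benzyl-2-oxooxazolidin-3-yl]-5-oxopentanoate | CC(=O)OCC(=O)CC[C@H](CC=O)[C@H](C(=O)N1[C@H](Cc2ccccc2)COC1=O)CCC(=O)OC(C)(C)C | intermediate
18 | tert-butyl (4R)-4-[(1R)-3-(acetoxymethyl)-2-formyl-3-hydroxycyclopentyl]-5-[(4R)-4-benzyl-2-oxooxazolidin-3-yl]-5-oxopentanoate, mixture of isomers at ring C-2 and C-3 | CC(=O)OCC1(O)CC[C@@H]([C@H](C(=O)N2[C@H](Cc3ccccc3)COC2=O)CCC(=O)OC(C)(C)C)C1C=O | intermediate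
19 | tert-butyl (4R)-4-[(1S)-3-(acetoxymethyl)-2-formylcyclopent-2-en-1-yl]-5-[(4R)-4-benzyl-2-oxooxazolidin-3-yl]-5-oxopentanoate | CC(=O)OCC1=C(C=O)[C@H]([C@H](C(=O)N2[C@H](Cc3ccccc3)COC2=O)CCC(=O)OC(C)(C)C)CC1 | intermediate
20 | (4R)-4-[(1S)-3-(acetoxymethyl)-2-formylcyclopent-2-en-1-yl]-5-[(4R)-4-benzyl-2-oxooxazolidin-3-yl]-5-oxopentanoic acid | CC(=O)OCC1=C(C=O)[C@H]([C@H](C(=O)N2[C@H](Cc3ccccc3)COC2=O)CCC(=O)O)CC1 | intermediate
21 | 1,3-dioxoisoindolin-2-yl (4R)-4-[(1S)-3-(acetoxymethyl)-2-formylcyclopent-2-en-1-yl]-5-[(4R)-4-benzyl-2-oxooxazolidin-3-yl]-5-oxopentanoate | CC(=O)OCC1=C(C=O)[C@H]([C@H](C(=O)N2[C@H](Cc3ccccc3)COC2=O)CCC(=O)ON2C(=O)c3ccccc3C2=O)CC1 | intermediate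
22 | 1,3-dioxoisoindolin-2-yl (4R)-4-[(1S)-3-(acetoxymethyl)-2-(1,3-dioxolan-2-yl)cyclopent-2-en-1-yl]-5-[(4R)-4-benzyl-2-oxooxazolidin-3-yl]-5-oxopentanoate | CC(=O)OCC1=C(C2OCCO2)[C@H]([C@H](C(=O)N2[C@H](Cc3ccccc3)COC2=O)CCC(=O)ON2C(=O)c3ccccc3C2=O)CC1 | intermediate
23 | [(3S)-3-[(2R,5E)-1-[(4R)-4-benzyl-2-oxooxazolidin-3-yl]-6,10-dimethyl-1-oxoundeca-5,9-dien-2-yl]-2-(1,3-dioxolan-2-yl)cyclopent-1-en-1-yl]methyl acetate | CC(=O)OCC1=C(C2OCCO2)[C@H]([C@H](C(=O)N2[C@H](Cc3ccccc3)COC2=O)CC/C=C(\C)CCC=C(C)C)CC1 | intermediate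
24 | [(3S)-3-[(2R,5E)-6,10-dimethyl-1-oxoundeca-5,9-dien-2-yl]-2-(1,3-dioxolan-2-yl)cyclopent-1-en-1-yl]methyl acetate | CC(=O)OCC1=C(C2OCCO2)[C@H]([C@H](C=O)CC/C=C(\C)CCC=C(C)C)CC1 | intermediate
25 | [(3S)-2-formyl-3-[(2R,5E)-6,10-dimethyl-1-oxoundeca-5,9-dien-2-yl]cyclopent-1-en-1-yl]methyl acetate | CC(=O)OCC1=C(C=O)[C@H]([C@H](C=O)CC/C=C(\C)CCC=C(C)C)CC1 | target

**Count**
Total step count: 15. Longest linear sequence: 13 steps (steps 3 to 15); steps 1 and 2 make alkenyl iodide 4.

**Steps most likely to fail**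

Step 13. What may go wrong: ring closure of the primary radical onto the cyclopentene C=C before nickel captures it, or insertion of low-valent nickel into the allylic C–O bond of the acetate; either drains the cross-coupling. The fallback sets out from 22 and comes back at 23. Light-driven iododecarboxylation (LiI, PPh3 cat., blue light, MeCN), in which iodine-atom transfer should outrun any ring closure, would give the primary alkyl iodide F1. Zinc insertion (Zn dust, LiCl, THF) would give the alkylzinc iodide F2, and Negishi coupling of F2 with 4 (Pd(dppf)Cl2 cat., THF) would form the same bond by a polar organometallic path and return to 23.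

Step 5. What may go wrong: poor discrimination between the two diastereotopic α-methylene groups, so that the ring stereocentre forms as a mixture that is hard to separate. The fallback sets out from 11 and comes back at 15, bypassing steps 5 to 7. D-Proline-catalysed α-aminoxylation with nitrosobenzene (DMSO, rt), a catalyst-controlled desymmetrisation of 4-substituted cyclohexanones, would give the α-anilinooxy ketone F3 (the proline enantiomer is the one expected on the usual enamine model to oxygenate the methylene group that becomes the alkene CH). Hydrogenolysis of the N–O bond (H2, Pd/C, EtOAc) would give the hydroxy ketone F4, and acetylation (Ac2O, pyridine) the acetoxy ketone F5. Methylenation of the ketone with the Zn/CH2Br2/TiCl4 reagent would give the exocyclic alkene F6. A PdCl2(MeCN)2-catalysed [3,3] shift of the allylic acetate would then move the double bond into the ring and the acetate onto the exocyclic carbon, giving 15.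

Step 14. What may go wrong: hydride transfer that is not confined to the imide carbonyl (attack on the acetate, hydrozirconation of an alkene), or stalling at the hindered α-branched imide. The fallback sets out from 23 and comes back at 24. Reductive cleavage of the auxiliary with NaBH4 in THF/H2O at 0 °C would give the primary alcohol F7, and Dess–Martin oxidation (NaHCO3, CH2Cl2) of F7 would give 24.

Further compounds
F1 | step 13 | [(3S)-3-[(2R)-1-[(4R)-4-benzyl-2-oxooxazolidin-3-yl]-4-iodo-1-oxobutan-2-yl]-2-(1,3-dioxolan-2-yl)cyclopent-1-en-1-yl]methyl acetate | CC(=O)OCC1=C(C2OCCO2)[C@H]([C@H](C(=O)N2[C@H](Cc3ccccc3)COC2=O)CCI)CC1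
F2 | step 13 | {(3R)-3-[(1S)-3-(acetoxymethyl)-2-(1,3-dioxolan-2-yl)cyclopent-2-en-1-yl]-4-[(4R)-4-benzyl-2-oxooxazolidin-3-yl]-4-oxobutyl}zinc iodide | CC(=O)OCC1=C(C2OCCO2)[C@H]([C@H](C(=O)N2[C@H](Cc3ccccc3)COC2=O)CC[Zn]I)CC1
F3 | step 5 | tert-butyl (4R)-5-[(4R)-4-benzyl-2-oxooxazolidin-3-yl]-5-oxo-4-[(1R,3S)-4-oxo-3-(phenylaminooxy)cyclohexyl]pentanoate | O=C1[C@@H](ONc2ccccc2)C[C@H]([C@H](C(=O)N2[C@H](Cc3ccccc3)COC2=O)CCC(=O)OC(C)(C)C)CC1
F4 | step 5 | tert-butyl (4R)-5-[(4R)-4-benzyl-2-oxooxazolidin-3-yl]-4-[(1R,3S)-3-hydroxy-4-oxocyclohexyl]-5-oxopentanoate | O=C1[C@@H](O)C[C@H]([C@H](C(=O)N2[C@H](Cc3ccccc3)COC2=O)CCC(=O)OC(C)(C)C)CC1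
F5 | step 5 | tert-butyl (4R)-4-[(1R,3S)-3-acetoxy-4-oxocyclohexyl]-5-[(4R)-4-benzyl-2-oxooxazolidin-3-yl]-5-oxopentanoate | O=C1[C@@H](OC(C)=O)C[C@H]([C@H](C(=O)N2[C@H](Cc3ccccc3)COC2=O)CCC(=O)OC(C)(C)C)CC1
F6 | step 5 | tert-butyl (4R)-4-[(1R,3S)-3-acetoxy-4-methylidenecyclohexyl]-5-[(4R)-4-benzyl-2-oxooxazolidin-3-yl]-5-oxopentanoate | C=C1[C@@H](OC(C)=O)C[C@H]([C@H](C(=O)N2[C@H](Cc3ccccc3)COC2=O)CCC(=O)OC(C)(C)C)CC1
F7 | step 14 | [(3S)-3-[(2R,5E)-1-hydroxy-6,10-dimethylundeca-5,9-dien-2-yl]-2-(1,3-dioxolan-2-yl)cyclopent-1-en-1-yl]methyl acetate | CC(=O)OCC1=C(C2OCCO2)[C@H]([C@H](CO)CC/C=C(\C)CCC=C(C)C)CC1
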